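**Retrosynthetic overview**

1. Numbering each quinone ring C1(=O), C2(OH), C3(chain), C4(=O), C5(OMe), C6(Me): the chain-bearing C3 and the methyl-bearing C6 are para, and each sits between two oxygen-bearing carbons. Rings A and B are therefore 2-methyl-5-alkylresorcinol nuclei (C1 and C5 oxygens) of a C-methylated, fatty-acyl-primed tetraketide, carrying two later oxygens at C4 and C2.
2. Target 15 ⇒ bis-epoxyquinone 14 ⇒ bis-quinone 13 ⇒ bis(3-methoxy-2-methyl-5-alkylphenol) 12 ⇒ bis-resorcylate acetonide 9. The C4 oxygen comes from phenol oxidation; the C2 oxygen is placed on the carbon that carried the carboxyl.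
3. Key disconnection: the C2–C3 bond of ring A and of ring B. Both benzene rings close in one operation by aldol cycloaromatization of the two diketo-dioxinone termini of 8.
4. 8 ⇒ two molecules of methyl keto-dioxinone 4 (as dianion) plus the bis-Weinreb amide 7 of hexadecanedioic acid, which acts as a double starter unit. 4 comes from trimethyldioxinone 1 by γ-methylation and γ-acetylation.

Key step: step 5

Remark: the target is achiral; the labile methine centres of 4 and 8 and the epoxide centres of 14 are carried as stereoisomer mixtures because all are erased before the target.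

**Route**

Step 1
Reactants: 1 2,2,6-trimethyl-4H-1,3-dioxin-4-one
Product: 2 6-ethyl-2,2-dimethyl-4H-1,3-dioxin-4-one
Conditions: LiN(iPr)2, THF–DMPU, −78 °C; MeI, −78 to −40 °C
Reagents that add atoms: iodomethane, CI
Why: Kinetic deprotonation of the 6-methyl group gives the lithium dienolate, which iodomethane alkylates at the γ-carbon in the presence of DMPU (vinylogous enolate γ-alkylation), the usual way to homologate the 6-substituent of this dioxinone.

Step 2
Reactants: 2 6-ethyl-2,2-dimethyl-4H-1,3-dioxin-4-one; 3 acetyl chloride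
Product: 4 2,2-dimethyl-6-(3-oxobutan-2-yl)-4H-1,3-dioxin-4-one (racemic, labile methine)
Conditions: LiN(SiMe3)2 (1 equiv per 2), THF, −78 °C; AcCl (0.5 equiv), −78 °C; aq. NH4Cl
Reagents that add atoms: none
Why: γ-C-Acylation of the lithium dienolate of 2 by acetyl chloride (vinylogous Claisen-type acylation, established for the 6-methyl parent) installs the ketone, a second equivalent of dienolate absorbing the acidic product proton; the new methine centre is racemic and labile, which is immaterial because it becomes an aromatic carbon.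

Step 3
Reactants: 5 hexadecanedioic acid
Product: 7 N1,N16-dimethoxy-N1,N16-dimethylhexadecanediamide, via bis-acylimidazolide 6 (not isolated)
Conditions: 1,1'-carbonyldiimidazole (CDI), THF, 40 °C; then MeNH(OMe)·HCl, rt
Reagents that add atoms: N,O-dimethylhydroxylamine hydrochloride, CNOC.Cl
Why: Activation of both carboxyl groups as acyl imidazolides followed by aminolysis with N,O-dimethylhydroxylamine is a standard Weinreb amide synthesis, driven by loss of CO2 in the activation.

Step 4
Reactants: 4 2,2-dimethyl-6-(3-oxobutan-2-yl)-4H-1,3-dioxin-4-one (2.6 equiv); 7 N1,N16-dimethoxy-N1,N16-dimethylhexadecanediamide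
Product: 8 2,23-bis(2,2-dimethyl-4-oxo-4H-1,3-dioxin-6-yl)tetracosane-3,5,20,22-tetraone (mixture of labile epimers, largely enolized)
Conditions: LiN(iPr)2 (5.3 equiv), THF, −78 to −40 °C; then 7, −78 to −20 °C; cold aq. NH4Cl
Reagents that add atoms: none
Why: Two-directional crossed Claisen condensation in which the dianion of 4 (deprotonated first at the methine between ketone and dioxinone, then at the acetyl methyl) reacts at its terminal, more basic carbon in the manner of a Weiler dianion, while the chelated tetrahedral adducts of the Weinreb amide collapse only on quench, so each end stops at the 1,3-diketone.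

Step 5
Reactants: 8 2,23-bis(2,2-dimethyl-4-oxo-4H-1,3-dioxin-6-yl)tetracosane-3,5,20,22-tetraone
Product: 9 1,14-bis(7-hydroxy-2,2,8-trimethyl-4-oxo-4H-1,3-benzodioxin-5-yl)tetradecane
Conditions: Et3N, CH2Cl2, rt; then silica gel
Reagents that add atoms: none
Why: Et3N reversibly removes the acidic C2–H and C23–H (each between a ketone and a dioxinone) to give a cross-conjugated dienolate whose dioxinone C5 adds to the chain-proximal ketone (C5 and C20 of the tetracosane chain, the former diacid carbonyls); E1cB loss of water from the aldolate and enolization of the remaining ring ketone then give the benzene ring, the overall change being the known aldol cycloaromatization of diketo-dioxinones to resorcylate acetonides, which mirrors the aldol closure of an alkylresorcinol synthase on a fatty-acyl-primed tetraketide. Each carbocycle closes by a 6-exo-trig aldol in which the enolate C=C–O unit of the dioxinone lies outside the forming ring (enolexo), and the two termini, insulated by fourteen methylenes, react independently. No stereocentre is created and the labile C2 and C23 centres are erased. The step needs aldol closure to outrun Claisen-type C-acylation, lactonization to pyranones and retro-Claisen cleavage; the dioxinone secures this because its carbonyl is locked in the heterocycle trans to the side chain, out of reach of the chain nucleophiles, while its C5–H sits cis to the chain as the only carbon nucleophile able to reach a ketone through a six-membered transition state, and the amine base at room temperature avoids the thermal acylketene pathway.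

Step 6
Reactants: 9 1,14-bis(7-hydroxy-2,2,8-trimethyl-4-oxo-4H-1,3-benzodioxin-5-yl)tetradecane
Product: 10 1,14-bis(7-methoxy-2,2,8-trimethyl-4-oxo-4H-1,3-benzodioxin-5-yl)tetradecane
Conditions: MeI, K2CO3, acetone, reflux
Reagents that add atoms: iodomethane, CI
Why: Williamson O-methylation of the only free phenol of each ring (the other resorcinol oxygen is tied up in the acetonide) under conditions that leave the benzodioxinone intact.

Step 7
Reactants: 10 1,14-bis(7-methoxy-2,2,8-trimethyl-4-oxo-4H-1,3-benzodioxin-5-yl)tetradecane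
Product: 11 6,6'-(tetradecane-1,14-diyl)bis(2-hydroxy-4-methoxy-3-methylbenzoic acid)
Conditions: KOH, DMSO–H2O, 80 °C; cold 1 M HCl
Reagents that add atoms: water, O (delivered as hydroxide from potassium hydroxide, [K+].[OH-])
Why: Saponification, in which hydroxide attacks the aryl ester carbonyl of the benzodioxinone and the resulting hemiketal loses acetone, frees the salicylic acid and its ortho phenol while the aryl methyl ethers are inert.

Step 8
Reactants: 11 6,6'-(tetradecane-1,14-diyl)bis(2-hydroxy-4-methoxy-3-methylbenzoic acid)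
Product: 12 5,5'-(tetradecane-1,14-diyl)bis(3-methoxy-2-methylphenol)
Conditions: N-methylpyrrolidone, 150 °C, N2
Reagents that add atoms: none
Why: Thermal protodecarboxylation of an ortho-hydroxy, para-methoxy benzoic acid through its ipso-protonated keto tautomer, the behaviour of orsellinic- and everninic-type acids, leaves hydrogen at the carbon that will later carry the hydroxyl.

Step 9
Reactants: 12 5,5'-(tetradecane-1,14-diyl)bis(3-methoxy-2-methylphenol)
Product: 13 6,6'-(tetradecane-1,14-diyl)bis(2-methoxy-3-methylcyclohexa-2,5-diene-1,4-dione)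
Conditions: (KSO3)2NO, KH2PO4, Bu4NHSO4, CH2Cl2–H2O, rt
Reagents that add atoms: potassium nitrosodisulfonate, [K+].[K+].[O-]S(=O)(=O)N([O])S(=O)(=O)[O-]
Why: Teuber oxidation, in which the nitrosodisulfonate radical abstracts the phenolic hydrogen and a second equivalent couples at the free para position (between the methoxy- and chain-bearing carbons) before loss of imidodisulfonate, gives the para-quinone as in oxidations of 3-methoxy-5-alkylphenols to 2-methoxy-6-alkylbenzoquinones.

Step 10
Reactants: 13 6,6'-(tetradecane-1,14-diyl)bis(2-methoxy-3-methylcyclohexa-2,5-diene-1,4-dione)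
Product: 14 1,14-bis(3-methoxy-4-methyl-2,5-dioxo-7-oxabicyclo[4.1.0]hept-3-en-1-yl)tetradecane (cis-fused epoxides, mixture of diastereomers)
Conditions: tBuOOH (in decane), DBU, CH2Cl2, 0 °C
Reagents that add atoms: tert-butyl hydroperoxide, CC(C)(C)OO
Why: Weitz–Scheffer nucleophilic epoxidation, in which the peroxide anion adds to the only unsubstituted quinone carbon (β to the more electrophilic carbonyl) and closes on oxygen while the tetrasubstituted, methoxy-donated double bond stays untouched; the two new centres of each ring are necessarily cis, and the diastereomer mixture over the two rings does not matter because all four centres are erased in the next step.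

Step 11
Reactants: 14 1,14-bis(3-methoxy-4-methyl-2,5-dioxo-7-oxabicyclo[4.1.0]hept-3-en-1-yl)tetradecane
Product: 15 3,3'-(tetradecane-1,14-diyl)bis(2-hydroxy-5-methoxy-6-methylcyclohexa-2,5-diene-1,4-dione) (CNP0278640.0)
Conditions: conc. H2SO4, 0 °C; ice–water
Reagents that add atoms: none
Why: Acid-promoted isomerization of the epoxyquinone (opening at the tertiary carbon, 1,2-hydride shift to the ene-trione, enolization), the reaction that turns 2-methylnaphthoquinone oxide into phthiocol, places the hydroxyl on the former C–H carbon next to the chain.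

**Compound list**

1 | 2,2,6-trimethyl-4H-1,3-dioxin-4-one | CC1=CC(=O)OC(C)(C)O1 | starting material
2 | 6-ethyl-2,2-dimethyl-4H-1,3-dioxin-4-one | CCC1=CC(=O)OC(C)(C)O1 | intermediate
3 | acetyl chloride | CC(Cl)=O | starting material
4 | 2,2-dimethyl-6-(3-oxobutan-2-yl)-4H-1,3-dioxin-4-one (racemic) | CC(=O)C(C)C1=CC(=O)OC(C)(C)O1 | intermediate
5 | hexadecanedioic acid | OC(=O)CCCCCCCCCCCCCCC(=O)O | starting material
6 | 1,16-di(1H-imidazol-1-yl)hexadecane-1,16-dione | O=C(n1ccnc1)CCCCCCCCCCCCCCC(=O)n1ccnc1 | intermediate (not isolated)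
7 | N1,N16-dimethoxy-N1,N16-dimethylhexadecanediamide | CON(C)C(=O)CCCCCCCCCCCCCCC(=O)N(C)OC | intermediate
8 | 2,23-bis(2,2-dimethyl-4-oxo-4H-1,3-dioxin-6-yl)tetracosane-3,5,20,22-tetraone (epimer mixture) | CC1(C)OC(=O)C=C(O1)C(C)C(=O)CC(=O)CCCCCCCCCCCCCCC(=O)CC(=O)C(C)C1=CC(=O)OC(C)(C)O1 | intermediate
9 | 1,14-bis(7-hydroxy-2,2,8-trimethyl-4-oxo-4H-1,3-benzodioxin-5-yl)tetradecane | CC1(C)OC(=O)c2c(CCCCCCCCCCCCCCc3cc(O)c(C)c4OC(C)(C)OC(=O)c34)cc(O)c(C)c2O1 | intermediate
10 | 1,14-bis(7-methoxy-2,2,8-trimethyl-4-oxo-4H-1,3-benzodioxin-5-yl)tetradecane | CC1(C)OC(=O)c2c(CCCCCCCCCCCCCCc3cc(OC)c(C)c4OC(C)(C)OC(=O)c34)cc(OC)c(C)c2O1 | intermediate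
11 | 6,6'-(tetradecane-1,14-diyl)bis(2-hydroxy-4-methoxy-3-methylbenzoic acid) | OC(=O)c1c(O)c(C)c(OC)cc1CCCCCCCCCCCCCCc1cc(OC)c(C)c(O)c1C(=O)O | intermediate
12 | 5,5'-(tetradecane-1,14-diyl)bis(3-methoxy-2-methylphenol) | Cc1c(O)cc(CCCCCCCCCCCCCCc2cc(O)c(C)c(OC)c2)cc1OC | intermediate
13 | 6,6'-(tetradecane-1,14-diyl)bis(2-methoxy-3-methylcyclohexa-2,5-diene-1,4-dione) | COC1=C(C)C(=O)C=C(CCCCCCCCCCCCCCC2=CC(=O)C(C)=C(OC)C2=O)C1=O | intermediate
14 | 1,14-bis(3-methoxy-4-methyl-2,5-dioxo-7-oxabicyclo[4.1.0]hept-3-en-1-yl)tetradecane (diastereomer mixture) | COC1=C(C)C(=O)C2OC2(CCCCCCCCCCCCCCC23OC2C(=O)C(C)=C(OC)C3=O)C1=O | intermediate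
15 | 3,3'-(tetradecane-1,14-diyl)bis(2-hydroxy-5-methoxy-6-methylcyclohexa-2,5-diene-1,4-dione) | COC1=C(C)C(=O)C(O)=C(CCCCCCCCCCCCCCC2=C(O)C(=O)C(C)=C(OC)C2=O)C1=O | target

**Step count**

Total steps: 11. Longest linear sequence: 10 (steps 1, 2, 4, 5, 6, 7, 8, 9, 10, 11); step 3 is a one-step branch.

**Steps most likely to fail**

Step 5 (key step). The double cyclization may go astray: one terminus may close while the other stalls at the aldol stage, or an enol oxygen may lactonize onto a thermally opened dioxinone to give a pyranone. The fallback keeps the same ring bond but changes the activation, starting from 8. Heating 8 in toluene with methanol at 110 °C opens each dioxinone by loss of acetone, and methanol captures the acylketene to give the open-chain bis(triketo ester) dimethyl 4,25-dimethyl-3,5,7,22,24,26-hexaoxooctacosanedioate F1. Cs2CO3 in MeOH followed by HCl–MeOH then closes the β-keto ester α-carbon onto the chain ketone and aromatizes to dimethyl 6,6'-(tetradecane-1,14-diyl)bis(2,4-dihydroxy-3-methylbenzoate) F2. The para hydroxyl, which is not hydrogen-bonded to the ester, is methylated selectively with MeI and K2CO3 (one equivalent per ring) to dimethyl 6,6'-(tetradecane-1,14-diyl)bis(2-hydroxy-4-methoxy-3-methylbenzoate) F3. Saponification with KOH in aqueous DMSO returns to the route at 11.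

Step 4. The dianion may be quenched by proton transfer from the α-methylenes of the amide, or the second acylation may lag, so that the mono-adduct accumulates. The fallback avoids the dianion and starts from 2 and 5. γ-Acylation of the lithium dienolate of 2 (LiN(SiMe3)2, THF, −78 °C) with allyl malonyl chloride gives allyl 4-(2,2-dimethyl-4-oxo-4H-1,3-dioxin-6-yl)-3-oxopentanoate F4. Diacid 5 is converted with oxalyl chloride and catalytic DMF into hexadecanedioyl dichloride F5. MgCl2 and pyridine in CH2Cl2 mediate double C-acylation of the magnesium enolate of F4 by F5 to give diallyl 2,19-bis[2-(2,2-dimethyl-4-oxo-4H-1,3-dioxin-6-yl)propanoyl]-3,18-dioxoicosanedioate F6. Pd(PPh3)4 (zerovalent palladium) and morpholine then remove the allyl groups with decarboxylation, coming back to the route at 8.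

Step 10. The peroxide anion or the base may attack the methoxy-bearing vinylogous ester carbon, with loss of the methoxy group, or the quinone may decompose under base. The fallback replaces steps 10 and 11 and starts from 13. Thiele–Winter acetoxylation (Ac2O, BF3·OEt2 or catalytic H2SO4) adds acetate at the only free ring position and gives 1,14-bis(2,3,6-triacetoxy-5-methoxy-4-methylphenyl)tetradecane F7. Methanolysis with HCl–MeOH and oxidation of the resulting hydroxyhydroquinone in air (or with FeCl3) arrives directly at 15.

**Further compounds**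

F1 | step 5 | dimethyl 4,25-dimethyl-3,5,7,22,24,26-hexaoxooctacosanedioate | COC(=O)CC(=O)C(C)C(=O)CC(=O)CCCCCCCCCCCCCCC(=O)CC(=O)C(C)C(=O)CC(=O)OC
F2 | step 5 | dimethyl 6,6'-(tetradecane-1,14-diyl)bis(2,4-dihydroxy-3-methylbenzoate) | COC(=O)c1c(O)c(C)c(O)cc1CCCCCCCCCCCCCCc1cc(O)c(C)c(O)c1C(=O)OC
F3 | step 5 | dimethyl 6,6'-(tetradecane-1,14-diyl)bis(2-hydroxy-4-methoxy-3-methylbenzoate) | COC(=O)c1c(O)c(C)c(OC)cc1CCCCCCCCCCCCCCc1cc(OC)c(C)c(O)c1C(=O)OC
F4 | step 4 | allyl 4-(2,2-dimethyl-4-oxo-4H-1,3-dioxin-6-yl)-3-oxopentanoate | C=CCOC(=O)CC(=O)C(C)C1=CC(=O)OC(C)(C)O1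
F5 | step 4 | hexadecanedioyl dichloride | ClC(=O)CCCCCCCCCCCCCCC(Cl)=O
F6 | step 4 | diallyl 2,19-bis[2-(2,2-dimethyl-4-oxo-4H-1,3-dioxin-6-yl)propanoyl]-3,18-dioxoicosanedioate | C=CCOC(=O)C(C(=O)C(C)C1=CC(=O)OC(C)(C)O1)C(=O)CCCCCCCCCCCCCCC(=O)C(C(=O)OCC=C)C(=O)C(C)C1=CC(=O)OC(C)(C)O1
F7 | step 10 | 1,14-bis(2,3,6-triacetoxy-5-methoxy-4-methylphenyl)tetradecane | CC(=O)Oc1c(C)c(OC)c(OC(C)=O)c(CCCCCCCCCCCCCCc2c(OC(C)=O)c(OC)c(C)c(OC(C)=O)c2OC(C)=O)c1OC(C)=O
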